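**Same decay.** Whether the charge was 10 mM or 20 mM, and with 1 equiv or 2 equiv of leaving ligand, the complex with one exchanged fell away at nearly the same fractional rate: I read 0.138 /h in the north-east run, 0.133 /h in the south run and 0.135 /h in the south-east run. So I treated it as a first-order loss, and the question became how long each portion of product stood in the flask.

| flask | starting complex | incoming ligand | leaving ligand | protic impurity | remark | time |
|---|---|---|---|---|---|---|
| north-east | 20 mM | 0.95 equiv | 1 equiv | 2 mM | run made earlier |  |
| south | 10 mM | 0.95 equiv | 1 equiv | 2 mM | run made earlier |  |
| north | 15 mM | 0.95 equiv | 1 equiv | 2 mM | run made earlier |  |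
| south-east | 20 mM | 0.95 equiv | 2 equiv | 2 mM | run made earlier |  |
| ash | 20 mM | 0.950 equiv (fed, over 10 h) | 1.00 equiv | 2.00 mM | all else is in the flask from the start; the feed brings no volume worth counting | 12 h |
| larch | 20 mM | 0.950 equiv | 1.00 equiv | 2.00 mM | everything together at the start | 12 h |
| elm | 20 mM (fed, over 10 h) | 0.950 equiv | 1.00 equiv | 2.00 mM | all else is in the flask from the start; the feed brings no volume worth counting | 12 h |

- north-east (time / h: complex with one exchanged / %, starting complex / %): 1.50: 60.9, 26.4; 4.00: 48.7, 17.0; 8.00: 29.4, 15.9; 12.0: 16.2, 14.9
- south (time / h: complex with one exchanged / %, starting complex / %): 1.33: 50.4, 42.6; 3.00: 50.8, 28.3; 6.00: 37.4, 21.5; 10.0: 22.0, 21.1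
- north (time / h: complex with one exchanged / %, starting complex / %): 2.50: 55.3, 24.3; 5.00: 42.4, 18.7; 8.00: 29.1, 18.1; 10.0: 21.6, 17.4
- south-east (time / h: complex with one exchanged / %, starting complex / %): 0.833: 58.1, 36.5; 2.00: 59.7, 23.3; 4.00: 48.8, 17.2; 10.0: 21.7, 15.2

(each reading ± 0.5 percentage points)

- which flask leads in amount of complex with one exchanged, in percent of the starting complex charged ("all alike" within 1.5 percentage points) (ash / larch / elm / all alike)
- how much complex with one exchanged is there at the end, in percent of the starting complex charged: ash
- how much complex with one exchanged is there at the end, in percent of the starting complex charged: larch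
- how much complex with one exchanged is there at the end, in percent of the starting complex charged: elm



**Main step.** I first let the fed incoming ligand, the limiting reagent, exchange as it arrived, so that product formed steadily over the feed time T. Integrating that steady making against the decay gave the survival factor, the share of product made during the feed that still stands at time t: (1 − e^(−kT))/(kT) · e^(−k(t − T)). For the ash flask this came to 41.3%, against 19.2% for product made at the very start of the larch flask. On the full charge of ligand, my figure for ash was 39.2%.

**Lost ligand.** The north-east run stalled with 14.9% of its starting complex left, more than the 5.00% that the ligand shortfall allows, so about 1.98 mM of ligand had gone elsewhere, close to the 2.00 mM of protic impurity charged. That left a made share of 85.1%, and my figure for ash fell to 35.1%.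

**The rest.** The larch flask repeats the north-east charge, so I expected its reading of 16.2%. None of the runs had ligand standing beside the impurity before the complex arrived, so I carried 35.1% over to elm while expecting that flask to come in below it, which put ash ahead in my reckoning.

**The forecast.** The forecast gave ash 36%, larch 16.2% and elm 34%, with ash leading, on the ground that “Feeding delays formation, so less product has time to decay”. The flasks gave ash 34.2%, larch 16.4% and elm 24.2%, with ash leading.

    complex with one exchanged + incoming ligand → leaving ligand + complex with two exchanged (k = 0.0750 /M/min)
    starting complex + incoming ligand → leaving ligand + complex with one exchanged (k = 2.10 /M/min)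
    incoming ligand ⇌ dormant form (K = 1.50, k = 4.70 × 10⁻⁴ /min)
    protic impurity + incoming ligand → quenched reagent (k = 0.820 /M/min)
    complex with one exchanged → over-reaction product (k = 0.00240 /min)

**Reading back.** Elm ended with 30.1% of its starting complex unused against 15.1% in larch, its protic impurity down to 2.22% of its charge. In ash, 83.0% of the starting complex had been used at the end, and the survival factor turned that into 34.3%. With the elm feed shortened to 1.00 h, the factor became 20.6%, which on my made share of 85.1% gave 17.5%, and that elm flask ended at 17.1%.

The data are calculated for an exercise, and the scatter is random.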